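Core numbering: C1 bridgehead C-OH, C2 CH2, C3 CH-N, C4 CH-O, C5 bridgehead CH, C6 CH-O, C7/C8 epoxide, C9 C=O. Ring A = C1-C2-C3-C4-C5-C9, ring B = C1-C9-C5-C6-C7-C8. Exo (axial) points towards C9, endo (equatorial) away from it.
Cuts, in retrosynthetic order: amide N-C1'; C3-N (C-H amination from a C4 carbamate); the epoxide C-O bonds at C7/C8; C4-C5 (aldol); C1-C2 (Grignard). In the acid: C2'=C3' (cross metathesis) and C7'-C8' (Weinreb ketone synthesis).
Forward: ring B is the ring of 2-methoxybenzoquinone, with C7=C8 parked as a cyclopentadiene adduct. Ring A closes by the aldol, C6 and the epoxide are then set, a temporary oxazolidinone ring brings in nitrogen, and the side chain is joined last.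
Enabling feature: on the chair of ring A the C4-O bond is axial, so a nitrene hung on it is gauche to only two C-H bonds, the equatorial C3-H and the bridgehead C5-H. The axial C3-H is anti and out of reach, and C5-H is switched off by the adjacent C9 ketone, which leaves the equatorial C3-H, exactly where the cis nitrogen of the target sits.
Stereochemistry: one catalytic asymmetric Diels-Alder reaction supplies all chirality. It is relayed to C1 (convex-face Grignard), and C1 fixes C5 through the bridge. The shape of the bicycle fixes C6 (exo hydride, then Mitsunobu inversion) and C7/C8 (exo epoxidation). C4 comes from the reversible aldol, C3 from C4 by retentive insertion, and the E-alkene from metathesis.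

Key step: step 9

Assumption: the route is written for the oxazaborolidinium enantiomer that gives adduct 3 in the absolute sense drawn; both enantiomers of the catalyst are equally available.

Step 1
Reactants: 1 2-methoxy-1,4-benzoquinone; 2 cyclopentadiene (freshly cracked)
Product: 3 (1S,4R,4aS,8aR)-6-methoxy-1,4,4a,8a-tetrahydro-1,4-methanonaphthalene-5,8-dione (endo adduct)
Conditions: o-tolyl-diphenylprolinol oxazaborolidine·HNTf2 (10 mol %, whichever enantiomer gives the drawn configuration), CH2Cl2, -78 °C, dark
Reagents that add atoms: none
Why: Catalytic enantioselective Diels-Alder reaction with a chiral oxazaborolidinium Lewis acid: the cation binds the more basic vinylogous-ester carbonyl (core C6=O), the unsubstituted C7=C8 bond reacts endo on one enantioface, and the four new stereocentres serve only to make the two faces of the C1 carbonyl different.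

Step 2
Reactants: 3 endo adduct; 4 2-(2-bromoethyl)-1,3-dioxolane
Product: 6 endo-adduct carbinol bearing the 2-(1,3-dioxolan-2-yl)ethyl chain at core C1 (chain cis to the ring-fusion hydrogens; C1 S), via Grignard reagent 5 (not isolated)
Conditions: 4, Mg, THF, 25 °C; then 3, THF, -78 °C; pH 7 buffer
Reagents that add atoms: none
Why: Grignard 1,2-addition: C1=O is the electrophilic carbonyl because C6=O is deactivated as a vinylogous ester, and the reagent comes from the convex face (the side of the ring-fusion hydrogens, away from the norbornene C=C), which sets C1 as S.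

Step 3
Reactants: 6 endo-adduct carbinol
Product: 7 (S)-4-[2-(1,3-dioxolan-2-yl)ethyl]-4-hydroxy-3-methoxycyclohexa-2,5-dien-1-one
Conditions: Ph2O, NaHCO3 (solid), 250 °C, 20 min, N2 sweep
Reagents that add atoms: none
Why: Retro-Diels-Alder reaction, driven by loss of volatile cyclopentadiene and by conjugation of the released C7=C8 bond with C6=O; C1, now the only stereocentre, is quaternary and cannot racemise.

Step 4
Reactants: 7 p-quinol acetal
Product: 9 (1S,4S,5S)-1,4-dihydroxybicyclo[3.3.1]non-7-ene-6,9-dione (C4-OH axial), via dione aldehyde 8 (not isolated)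
Conditions: 1 M aq HCl, THF, 23 to 40 °C
Reagents that add atoms: water, O
Why: Acid hydrolysis of the dioxolane and of the vinylogous ester unmasks aldehyde and cyclic 1,3-dione 8, whose enol carbon C5 adds to the tethered aldehyde in a six-membered intramolecular aldol addition that cannot dehydrate (Bredt's rule); C5 is dictated by the C1 tether because only the cis-1,3 bridge can form, while C4 forms reversibly, the axial (exo) carbinol, whose C-O bond is anti to C5-C6 and turned away from the strongly dipolar enone carbonyl, being collected and the equatorial epimer being returned to the same equilibrating medium.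

Step 5
Reactants: 9 bicyclic aldol
Product: 11 C4 carbamate of 9, via N-trichloroacetyl carbamate 10 (not isolated)
Conditions: Cl3CC(O)NCO (1.05 equiv), CH2Cl2, -78 to -20 °C; then neutral Al2O3, CH2Cl2, rt
Reagents that add atoms: trichloroacetyl isocyanate, O=C=NC(=O)C(Cl)(Cl)Cl
Why: Carbamoylation of an alcohol with an acyl isocyanate followed by hydrolytic loss of the trichloroacetyl group on alumina: at low temperature one equivalent takes the secondary C4-OH in preference to the tertiary, hydrogen-bonded bridgehead C1-OH, capping O4 shuts off the retro-aldol, and the neutral work-up spares the non-enolisable 1,3-diketone.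

Step 6
Reactants: 11 enedione carbamate
Product: 12 4-exo-carbamoyloxy-1,6-endo-dihydroxybicyclo[3.3.1]non-7-en-9-one
Conditions: NaBH4, CeCl3·7H2O, MeOH, -78 °C
Reagents that add atoms: none
Why: Luche reduction: Ce(III) in methanol activates the more basic conjugated C6 carbonyl for 1,2-attack while the C9 ketone, flanked by a quaternary and a tertiary carbon and prone to hemiketal masking, lags behind, and hydride arrives from the open exo face of ring B as is the rule for bicyclo[3.3.1]nonan-2-ones, giving the equatorial (endo) C6 alcohol that the next step inverts.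

Step 7
Reactants: 12 endo allylic alcohol
Product: 13 4-exo-carbamoyloxy-1-hydroxy-6-exo-(4-nitrobenzoyloxy)bicyclo[3.3.1]non-7-en-9-one
Conditions: 4-O2NC6H4CO2H, PPh3, DIAD, THF, 0 °C to rt
Reagents that add atoms: 4-nitrobenzoic acid, O=C(O)c1ccc(cc1)[N+](=O)[O-]
Why: Mitsunobu reaction: the equatorial allylic oxyphosphonium group is displaced by carboxylate in an SN2 sense from the unhindered exo face, which inverts C6 to the axial configuration of the target, while the tertiary C1-OH and the weakly acidic carbamate NH2 stay out and elimination towards C5 is barred by Bredt's rule; the ester then serves as the C6 protecting group.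

Step 8
Reactants: 13 exo allylic ester
Product: 14 C4 carbamate of the 7,8-exo-epoxy-1-hydroxy-6-exo-(4-nitrobenzoyloxy)bicyclo[3.3.1]nonan-9-one
Conditions: dimethyldioxirane (acetone solution), CH2Cl2, 0 °C to rt
Reagents that add atoms: dimethyldioxirane, CC1(C)OO1
Why: Dioxirane epoxidation of a cis-alkene: the endo face of C7=C8 is closed by the C2-C4 bridge (the endo C3-H lies under C7) and the allylic C1-OH can hydrogen-bond the oxidant on the exo face, so oxygen is delivered exo, cis to C1-OH and C6-O, and the neutral reagent avoids Baeyer-Villiger attack on the alpha-oxygenated C9 ketone.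

Step 9
Reactants: 14 fully oxygenated C4 carbamate
Product: 16 C3/C4 cis-fused oxazolidinone of the complete core (C6 4-nitrobenzoate), via iminoiodinane 15 (not isolated)
Conditions: Rh2(esp)2 (3 mol %), PhI(OAc)2 (1.5 equiv), MgO (2.5 equiv), CH2Cl2, 40 °C
Reagents that add atoms: none
Why: PhI(OAc)2 condenses with the carbamate NH2 to iminoiodinane 15, which transfers its nitrogen to the dirhodium core, and the resulting electrophilic rhodium nitrene inserts into a C-H bond in one concerted, asynchronous event that keeps the configuration of the carbon attacked; the closest known reaction type is the rhodium-catalysed intramolecular C-H amination of primary carbamates to oxazolidinones. The new ring (O4, C=O, N, C3, C4) closes by 1,5-insertion, that is through a five-membered cyclic transition state, and on a cyclohexane chair such a ring can only be cis-fused. C4-O is axial on ring A, so the equatorial C3-H stands gauche to it and within reach whereas the axial C3-H is antiperiplanar and cannot be touched: the new C3 stereocentre (N equatorial, cis to O4) is thus dictated by C4. The site selectivity needed is C3-H over the only other gauche C-H bond, the bridgehead C5-H, and the substrate supplies it because C5-H is alpha to the C9 ketone and beta to both the C6 ester oxygen and the carbamate oxygen, hence too electron-poor for the nitrene, and is shielded by both rings. MgO traps the acetic acid released, so epoxide, 4-nitrobenzoate and the tertiary alpha-ketol see neither acid nor base.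

Step 10
Reactants: 16 oxazolidinone
Product: 17 N-Boc oxazolidinone
Conditions: Boc2O (1.1 equiv), Et3N, DMAP (cat.), THF, 0 °C to rt
Reagents that add atoms: di-tert-butyl dicarbonate, CC(C)(C)OC(=O)OC(=O)OC(C)(C)C
Why: DMAP-catalysed N-acylation of the acidic oxazolidinone N-H, which turns the ring carbonyl into an imide-type carbonyl that mild alkoxide can open; the tertiary C1-OH reacts far more slowly.

Step 11
Reactants: 17 N-Boc oxazolidinone
Product: 18 N-Boc amino triol of the complete core
Conditions: Cs2CO3 (0.3 equiv), MeOH, 0 °C
Reagents that add atoms: none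
Why: Base-catalysed methanolysis (transesterification): methoxide attacks the less hindered ring carbonyl and expels the Boc-stabilised nitrogen, the C4 methyl carbonate so formed and the activated 4-nitrobenzoate are transesterified in the same pot, no stereocentre is touched, and Payne migration is impossible because both hydroxyls flanking the epoxide are cis to it.

Step 12
Reactants: 19 hex-5-enoic acid
Product: 21 N-methoxy-N-methylhex-5-enamide, via acyl imidazole 20 (not isolated)
Conditions: CDI, CH2Cl2, rt; then MeNH(OMe)·HCl, rt
Reagents that add atoms: N,O-dimethylhydroxylamine hydrochloride, CNOC.Cl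
Why: Weinreb amide formation by way of the acyl imidazole, a standard activation that leaves the terminal alkene alone.

Step 13
Reactants: 21 Weinreb amide; 22 n-pentylmagnesium bromide
Product: 23 undec-1-en-6-one
Conditions: THF, 0 °C; aq NH4Cl
Reagents that add atoms: none
Why: Weinreb ketone synthesis: the magnesium-chelated tetrahedral adduct survives until work-up, so a second addition does not occur.

Step 14
Reactants: 23 undec-1-en-6-one; 24 acrylic acid
Product: 25 (E)-7-oxododec-2-enoic acid
Conditions: Hoveyda-Grubbs II (3 mol %), acrylic acid (3 equiv), CH2Cl2, 40 °C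
Reagents that add atoms: none
Why: Olefin cross metathesis between a rapidly reacting terminal alkene and an electron-poor acrylate partner, which is selective for the cross product and gives the conjugated E-alkene under thermodynamic control.

Step 15
Reactants: 18 N-Boc amino triol; 25 (E)-7-oxododec-2-enoic acid
Product: 28 target, via ammonium trifluoroacetate 26 (not isolated), via benzotriazolyl ester 27 (not isolated)
Conditions: 18, TFA, CH2Cl2, 0 °C, evaporate; 25, EDC·HCl, HOBt, DMF, 0 °C; combine, iPr2NEt, 0 °C to rt
Reagents that add atoms: none
Why: Acidolytic Boc cleavage followed by carbodiimide/HOBt amide coupling: the primary amine outruns the three hydroxyls for active ester 27, and the epoxide survives the brief acid contact because backside opening would have to come from the blocked endo face.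

Compound list
1 | 2-methoxy-1,4-benzoquinone | COC1=CC(=O)C=CC1=O | starting material
2 | cyclopentadiene | C1C=CC=C1 | starting material
3 | (1S,4R,4aS,8aR)-6-methoxy-1,4,4a,8a-tetrahydro-1,4-methanonaphthalene-5,8-dione, endo adduct (C5=O is core C1, C8=O is core C6) | O=C1C(OC)=CC(=O)[C@H]2[C@@H]1[C@H]3C=C[C@@H]2C3 | intermediate
4 | 2-(2-bromoethyl)-1,3-dioxolane | BrCCC1OCCO1 | starting material
5 | [2-(1,3-dioxolan-2-yl)ethyl]magnesium bromide (not isolated) | Br[Mg]CCC1OCCO1 | intermediate
6 | adduct 3 with the carbonyl next to C-OMe (core C1) turned into C(OH)CH2CH2(1,3-dioxolan-2-yl); chain on the convex face, cis to both ring-fusion H, OH on the concave face; core C1 S | O1CCOC1CC[C@@]2(O)C(OC)=CC(=O)[C@H]3[C@@H]2[C@H]4C=C[C@@H]3C4 | intermediate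
7 | (S)-4-[2-(1,3-dioxolan-2-yl)ethyl]-4-hydroxy-3-methoxycyclohexa-2,5-dien-1-one | O1CCOC1CC[C@@]2(O)C(OC)=CC(=O)C=C2 | intermediate
8 | 3-[(1S)-1-hydroxy-2,4-dioxocyclohex-5-en-1-yl]propanal (not isolated) | O=CCC[C@@]1(O)C(=O)CC(=O)C=C1 | intermediate
9 | (1S,4S,5S)-1,4-dihydroxybicyclo[3.3.1]non-7-ene-6,9-dione (core numbering; C4-OH axial/exo) | C1C[C@@]2(O)C(=O)[C@H](C(=O)C=C2)[C@H]1O | intermediate
10 | C4 N-(trichloroacetyl)carbamate of 9 (not isolated) | C1C[C@@]2(O)C(=O)[C@H](C(=O)C=C2)[C@H]1OC(=O)NC(=O)C(Cl)(Cl)Cl | intermediate
11 | (1S,4S,5S)-4-carbamoyloxy-1-hydroxybicyclo[3.3.1]non-7-ene-6,9-dione (carbamate axial/exo) | C1C[C@@]2(O)C(=O)[C@H](C(=O)C=C2)[C@H]1OC(N)=O | intermediate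
12 | 11 with C6=O reduced to the equatorial (endo) allylic alcohol | C1C[C@@]2(O)C(=O)[C@H]([C@@H](O)C=C2)[C@H]1OC(N)=O | intermediate
13 | C6-inverted axial (exo) 4-nitrobenzoate of 12 | C1C[C@@]2(O)C(=O)[C@H]([C@H](OC(=O)c3ccc(cc3)[N+](=O)[O-])C=C2)[C@H]1OC(N)=O | intermediate
14 | 7,8-exo-epoxide of 13 (epoxide O cis to C1-OH and to C6-O); precursor of the key step | C1C[C@@]2(O)C(=O)[C@H]([C@H](OC(=O)c4ccc(cc4)[N+](=O)[O-])[C@@H]3O[C@@H]32)[C@H]1OC(N)=O | intermediate
15 | N-(phenyl-lambda3-iodanylidene) derivative of carbamate 14 (not isolated) | C1C[C@@]2(O)C(=O)[C@H]([C@H](OC(=O)c4ccc(cc4)[N+](=O)[O-])[C@@H]3O[C@@H]32)[C@H]1OC(=O)N=Ic5ccccc5 | intermediate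
16 | C3/C4 cis-fused oxazolidinone (N equatorial on C3, O axial on C4), C6 4-nitrobenzoate; product of the key step | O=C1N[C@H]2C[C@@]3(O)C(=O)[C@H]([C@H](OC(=O)c5ccc(cc5)[N+](=O)[O-])[C@@H]4O[C@@H]43)[C@H]2O1 | intermediate
17 | N-Boc derivative of 16 | O=C1N(C(=O)OC(C)(C)C)[C@H]2C[C@@]3(O)C(=O)[C@H]([C@H](OC(=O)c5ccc(cc5)[N+](=O)[O-])[C@@H]4O[C@@H]43)[C@H]2O1 | intermediate
18 | tert-butyl carbamate of the core amine (free C1, C4 and C6 hydroxyls, configuration as in the target) | CC(C)(C)OC(=O)N[C@H]1C[C@@]2(O)C(=O)[C@H]([C@H](O)[C@@H]3O[C@@H]32)[C@H]1O | intermediate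
19 | hex-5-enoic acid | C=CCCCC(=O)O | starting material
20 | 1-(hex-5-enoyl)imidazole (not isolated) | C=CCCCC(=O)n1ccnc1 | intermediate
21 | N-methoxy-N-methylhex-5-enamide | C=CCCCC(=O)N(C)OC | intermediate
22 | n-pentylmagnesium bromide | CCCCC[Mg]Br | starting material
23 | undec-1-en-6-one | C=CCCCC(=O)CCCCC | intermediate
24 | acrylic acid | C=CC(=O)O | starting material
25 | (E)-7-oxododec-2-enoic acid | CCCCCC(=O)CCC/C=C/C(=O)O | intermediate
26 | trifluoroacetate salt of the core amine (not isolated) | [NH3+][C@H]1C[C@@]2(O)C(=O)[C@H]([C@H](O)[C@@H]3O[C@@H]32)[C@H]1O.[O-]C(=O)C(F)(F)F | intermediate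
27 | benzotriazol-1-yl (E)-7-oxododec-2-enoate (not isolated) | CCCCCC(=O)CCC/C=C/C(=O)On1nnc2ccccc12 | intermediate
28 | target, core (1S,3S,4R,5S,6S,7S,8S) in the numbering used here | CCCCCC(=O)CCC/C=C/C(=O)N[C@H]1C[C@@]2(O)C(=O)[C@H]([C@H](O)[C@@H]3O[C@@H]32)[C@H]1O | target

Total step count: 15. Longest linear sequence: 12 (steps 1-11 and 15).

Steps most likely to fail

Step 4.
- Risk: the aldol is an equilibrium with little inherent bias at C4. The open hydroxy aldehyde can rest as a lactol or enol hemiacetal. Prolonged acid can trigger an aromatising 1,2-alkyl shift of the quinol.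
- Fallback (sets out from 7, returns at 9): C4 is corrected by substitution instead of equilibration. The equatorial C4 epimer F1, delivered by the same acid treatment of 7, undergoes a Mitsunobu reaction with chloroacetic acid. Attack comes from the exo face, and an equatorial leaving group on the rigid chair has no antiperiplanar hydrogen. This gives the axial chloroacetate F2, which thiourea in warm ethanol cleaves under neutral conditions to 9.

Step 9.
- Risk: insertion into an unactivated methylene next to the carbamate oxygen may be slower than decay of the nitrene. It may also lose out to oxidation at the carbinol C4-H with loss of the tether, or to attack of iodine(III) on the crowded, fully oxygenated substrate.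
- Fallback (sets out from 11, returns at 16): the amination is moved to the least functionalised bicycle.
  - Carbamate 11 under the same rhodium/iodine(III) system gives the enedione oxazolidinone F3. Here C5-H is flanked by two ketones and the electron-poor enone is out of reach.
  - Luche reduction gives the endo allylic alcohol F4.
  - Mitsunobu inversion gives the exo 4-nitrobenzoate F5.
  - Dioxirane epoxidation of F5 gives 16.

Step 6.
- Risk: hydride may also attack the strained, inductively activated C9 ketone, so that chemoselectivity between the two carbonyls is lost.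
- Fallback (sets out from 11, returns at 13): selectivity is moved from the reduction to the later steps.
  - Excess NaBH4/CeCl3 reduces both carbonyls to the C6,C9-diol F6. C6-OH is endo. C9-OH lies on the ring A side, because the axial carbamate blocks that face to hydride.
  - The Mitsunobu reaction engages only the allylic C6-OH, since the C9 carbinol cannot be displaced from the rear, and gives the C6 exo ester C9-alcohol F7.
  - Dess-Martin oxidation of the remaining secondary alcohol restores the ketone of 13.

Further compounds
F1 | step 4 | C4 epimer of 9 (C4-OH equatorial/endo) | C1C[C@@]2(O)C(=O)[C@H](C(=O)C=C2)[C@@H]1O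
F2 | step 4 | C4 axial chloroacetate of 9 | C1C[C@@]2(O)C(=O)[C@H](C(=O)C=C2)[C@H]1OC(=O)CCl
F3 | step 9 | C3/C4 cis-fused oxazolidinone of the enedione | O=C1N[C@H]2C[C@@]3(O)C(=O)[C@H](C(=O)C=C3)[C@H]2O1
F4 | step 9 | C6 endo allylic alcohol of F3 | O=C1N[C@H]2C[C@@]3(O)C(=O)[C@H]([C@@H](O)C=C3)[C@H]2O1
F5 | step 9 | C6 exo 4-nitrobenzoate from F4 | O=C1N[C@H]2C[C@@]3(O)C(=O)[C@H]([C@H](OC(=O)c4ccc(cc4)[N+](=O)[O-])C=C3)[C@H]2O1
F6 | step 6 | C6,C9-diol of 11 (C6-OH endo, C9-OH over ring A) | C1C[C@@]2(O)[C@@H](O)[C@H]([C@@H](O)C=C2)[C@H]1OC(N)=O
F7 | step 6 | C6 exo 4-nitrobenzoate of F6 with free C9-OH | C1C[C@@]2(O)[C@@H](O)[C@H]([C@H](OC(=O)c3ccc(cc3)[N+](=O)[O-])C=C2)[C@H]1OC(N)=O
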